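**Plan**

- Retrosynthesis: the ring oxygen of the 29-membered lactone, which sits between the carbonyl carbon C1 and C28, is taken out (Baeyer–Villiger in reverse), leaving cyclooctacosanone. The bond between the ketone carbonyl carbon and one α-carbon is then cut back to the two ester carbonyls of dimethyl octacosanedioate (acyloin coupling, the extra hydroxyl removed afterwards). The central C14–C15 bond of that diester is cut into two C15 half esters that each give up CO2 (Kolbe coupling).
- Enabling feature: without the ring oxygen the ring is a 28-membered carbocycle whose single C=O is flanked by two equivalent CH2 groups. Oxygen may therefore enter either C(=O)–CH2 bond, and the carbocycle may be closed at the carbonyl carbon itself.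
- Forward order: the chain is joined first (C14–C15), then the only ring, the 28-membered carbocycle, is closed (C1–C2), then the ring grows by one atom to the 29-membered lactone.
- Stereochemistry: the target is achiral. The one stereocentre on the way, the carbinol carbon of the acyloin, is racemic and is erased in the next step.

Key step: step 4

Remark: octacosanolide is taken as the lactone of 28-hydroxyoctacosanoic acid (oxacyclononacosan-2-one: one C=O, 27 CH2, one ring oxygen), as the SMILES shows.

**Route**

Step 1
Reactants: 1 pentadecanedioic acid; 2 methanol (two molecules)
Product: 3 dimethyl pentadecanedioate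
Conditions: MeOH (solvent, large excess), H2SO4 (cat.), reflux
Reagents that add atoms: methanol, CO (compound 2 itself, which is also the solvent; one molecule enters at each of the two carboxyl groups)
Why: Fischer esterification, in which each carboxyl group of 1 takes up one molecule of methanol and the large excess of methanol drives both equilibria to the diester.

Step 2
Reactants: 3 dimethyl pentadecanedioate
Product: 5 15-methoxy-15-oxopentadecanoic acid (monomethyl pentadecanedioate), via barium bis(15-methoxy-15-oxopentadecanoate) 4 (not isolated)
Conditions: Ba(OH)2 (0.5 equiv), MeOH, rt; then 2 M HCl added to the suspension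
Reagents that add atoms: barium dihydroxide Ba(OH)2, [Ba+2].[OH-].[OH-] (the barium ion stands in 4; a hydroxide oxygen becomes a carboxyl oxygen of 5)
Why: Selective monosaponification should result because the barium salt of the half ester precipitates from methanol as it forms and is withdrawn from further hydrolysis, while the limiting base leaves only recoverable diester 3.

Step 3
Reactants: 5 15-methoxy-15-oxopentadecanoic acid (two molecules)
Product: 6 dimethyl octacosanedioate
Conditions: NaOMe (0.05 equiv), MeOH, smooth Pt anode and Pt cathode, undivided cell, constant high current density, 50 °C
Reagents that add atoms: none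
Why: Kolbe electrolysis should oxidise the partly neutralised carboxylate at platinum, and after loss of CO2 the primary C14 radicals bearing the inert ester terminus dimerise to the C28 diester, which crystallises on cooling.

Step 4
Reactants: 6 dimethyl octacosanedioate
Product: 8 racemic 2-hydroxycyclooctacosanone, via 1,2-bis(trimethylsilyloxy)cyclooctacos-1-ene 7 (not isolated)
Conditions: Na (dispersion, excess), Me3SiCl (excess), toluene, reflux, slow addition of 6, Ar; filter, concentrate; then 1 M HCl, THF, rt, Ar
Reagents that add atoms: chlorotrimethylsilane, C[Si](C)(C)Cl (its Me3Si groups stand in intermediate 7 only; none of its atoms remain in 8)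
Why: Sodium transfers electrons to both ester carbonyls of 6 to give ketyl radical anions that join carbon to carbon; the two methoxides leave to give the ring 1,2-diketone, and two further electrons give the enediolate, which Me3SiCl traps as 7 (acyloin condensation in its Rühlmann silyl-trapping form, a directly applicable known reaction type). The 28-membered carbocycle is closed by this end-to-end C1–C2 coupling of one chain whose two ester termini sit on the metal surface, a mode of closure known to serve large rings without extreme dilution. The one new stereocentre, the carbinol carbon of 8, arises when the symmetric enediol set free on acidic desilylation tautomerises by unbiased protonation at carbon, so 8 is racemic, which is harmless because step 5 removes the centre. The step needs ring closure to win over intermolecular coupling and over base-driven Dieckmann or Claisen condensation; slow addition of 6 to excess dispersed sodium keeps free diester scarce, and Me3SiCl takes up methoxide as MeOSiMe3 and shields the enediolate. The hydrolysis is run under argon because the free acyloin is prone to air oxidation to the 1,2-diketone.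

Step 5
Reactants: 8 racemic 2-hydroxycyclooctacosanone
Product: 9 cyclooctacosanone
Conditions: Zn dust, conc. HCl, AcOH (toluene as co-solvent if needed), 75–80 °C
Reagents that add atoms: none
Why: Dissolving-metal reduction of the α-ketol (Zn/HCl in acetic acid, the classical deoxygenation of macrocyclic acyloins) should expel the α-hydroxyl as water through the zinc enolate and leave the symmetric ketone, removing the only stereocentre.

Step 6
Reactants: 9 cyclooctacosanone
Product: 10 octacosanolide (oxacyclononacosan-2-one)
Conditions: (CF3CO)2O, urea·H2O2, Na2HPO4, CH2Cl2, 0 °C to rt
Reagents that add atoms: trifluoroperacetic acid, OOC(=O)C(F)(F)F, made in the flask from urea–hydrogen peroxide (OO.NC(N)=O) and trifluoroacetic anhydride (O=C(OC(=O)C(F)(F)F)C(F)(F)F); it delivers the ring oxygen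
Why: Baeyer–Villiger oxidation with this strong peracid should insert oxygen into the unstrained macrocyclic ketone, and since both α-carbons are equivalent CH2 groups either migration gives the same lactone, while the phosphate buffer guards the product against acid-promoted ring opening.

**Compound list**

1 | pentadecanedioic acid | OC(=O)CCCCCCCCCCCCCC(=O)O | starting material
2 | methanol | CO | starting material
3 | dimethyl pentadecanedioate | COC(=O)CCCCCCCCCCCCCC(=O)OC | intermediate
4 | barium bis(15-methoxy-15-oxopentadecanoate) | [Ba+2].COC(=O)CCCCCCCCCCCCCC([O-])=O.COC(=O)CCCCCCCCCCCCCC([O-])=O | intermediate (not isolated)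
5 | 15-methoxy-15-oxopentadecanoic acid (monomethyl pentadecanedioate) | COC(=O)CCCCCCCCCCCCCC(=O)O | intermediate
6 | dimethyl octacosanedioate | COC(=O)CCCCCCCCCCCCCCCCCCCCCCCCCCC(=O)OC | intermediate
7 | 1,2-bis(trimethylsilyloxy)cyclooctacos-1-ene (double-bond geometry immaterial, not specified) | C[Si](C)(C)OC1=C(O[Si](C)(C)C)CCCCCCCCCCCCCCCCCCCCCCCCCC1 | intermediate (not isolated)
8 | 2-hydroxycyclooctacosanone (racemic) | O=C1CCCCCCCCCCCCCCCCCCCCCCCCCCC1O | intermediate
9 | cyclooctacosanone | O=C1CCCCCCCCCCCCCCCCCCCCCCCCCCC1 | intermediate
10 | octacosanolide (oxacyclononacosan-2-one), achiral | O=C1CCCCCCCCCCCCCCCCCCCCCCCCCCCO1 | target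

**Step count**

Total steps: 6. Longest linear sequence: 6 steps (1 → 3 → 5 → 6 → 8 → 9 → 10).

**Steps most likely to fail, with fallbacks**

Step 4. Intermolecular reductive coupling and base-driven ester condensation may outrun ring closure, and the sparingly soluble diester may react incompletely, so that oligomeric acyloins form. The fallback sets out from 6 and closes the same C1–C2 bond by carbonyl olefination. LiAlH4 in THF at reflux should give octacosane-1,28-diol F1. Oxidation with TEMPO and PhI(OAc)2 in warm CH2Cl2 should give octacosanedial F2. Intramolecular McMurry coupling (TiCl3(DME)1.5, Zn–Cu couple, DME, reflux, addition of F2 over about a day) should join the two aldehyde carbons to give cyclooctacosene F3 as an E/Z mixture. Wacker-type oxidation of the internal alkene (Pd(OAc)2 cat., 1,4-benzoquinone, HBF4, DMA–MeCN–H2O, rt to 40 °C) should give a single ketone, because both alkene carbons are equivalent. The route is rejoined at 9.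

Step 3. The crystallising product may passivate the anode, and two-electron oxidation to cationic (Hofer–Moest) products or radical disproportionation may divert the C14 radicals from dimerisation. The fallback sets out from 5 and joins the same C14–C15 bond without electrolysis. Hunsdiecker bromodecarboxylation in the Cristol–Firth form (red HgO, Br2, CCl4, reflux, dark) should give methyl 14-bromotetradecanoate F4. Nickel-catalysed reductive homocoupling of this primary bromide (NiCl2·DME cat., 4,4',4''-tri-tert-butyl-2,2':6',2''-terpyridine, NaI, Mn powder, DMF, 40 °C), which tolerates esters, should give the C28 diester. The route is rejoined at 6.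

Step 6. Oxygen insertion into the unstrained, hindered macrocyclic ketone may be slow, and on long exposure the acid may open the lactone and lead to oligomers. The fallback sets out from 8, before the deoxygenation, and builds the ester bond by lactonisation. Cleavage of the α-ketol with H5IO6 in THF at rt should give 28-oxooctacosanoic acid F5. NaBH4 in EtOH–THF with one equivalent of NaOH should reduce only the aldehyde to give 28-hydroxyoctacosanoic acid F6. Yamaguchi activation (2,4,6-trichlorobenzoyl chloride, Et3N, THF) should give 28-hydroxyoctacosanoic 2,4,6-trichlorobenzoic anhydride F7, which is added slowly to DMAP in refluxing toluene at high dilution to close the 29-membered lactone. The route is rejoined at 10.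

**Further compounds**

F1 | step 4 | octacosane-1,28-diol | OCCCCCCCCCCCCCCCCCCCCCCCCCCCCO
F2 | step 4 | octacosanedial | O=CCCCCCCCCCCCCCCCCCCCCCCCCCCC=O
F3 | step 4 | cyclooctacosene (E/Z mixture) | C1=CCCCCCCCCCCCCCCCCCCCCCCCCCC1
F4 | step 3 | methyl 14-bromotetradecanoate | COC(=O)CCCCCCCCCCCCCBr
F5 | step 6 | 28-oxooctacosanoic acid | O=CCCCCCCCCCCCCCCCCCCCCCCCCCCC(=O)O
F6 | step 6 | 28-hydroxyoctacosanoic acid | OCCCCCCCCCCCCCCCCCCCCCCCCCCCC(=O)O
F7 | step 6 | 28-hydroxyoctacosanoic 2,4,6-trichlorobenzoic anhydride | OCCCCCCCCCCCCCCCCCCCCCCCCCCCC(=O)OC(=O)c1c(Cl)cc(Cl)cc1Cl
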